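The readings come from a simulation for substances that don't exist, noise included.

Friday's enzyme works faster than Sunday's: the starting material turned per enzyme per second, the turnover number, is 23.5 s⁻¹ from Friday's reading at 10.0 min and 8.30 s⁻¹ from Sunday's at 30.0 min.

| flask | starting material | gas | free enzyme | temperature | remark | time |
|---|---|---|---|---|---|---|
| Sunday's | 0.10 M | 13 mM (held) | 3.6 µM | 14 °C | run made earlier |  |
| Friday's | 0.10 M | 13 mM (held) | 4.8 µM | 31 °C | run made earlier |  |
| cedar | 0.10 M | 13 mM (held) | 4.0 µM |  | at 7 °C throughout | 10 min |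
| alder | 0.10 M | 13 mM (held) | 2.6 µM |  | at 37 °C until 12 min, from then on at 7 °C | 40 min |

| run | time / min | target / % |
|---|---|---|
| Sunday's | 5.00 | 9.4 |
| Sunday's | 10.0 | 17.7 |
| Sunday's | 20.0 | 36.0 |
| Sunday's | 30.0 | 53.8 |
| Sunday's | 60.0 | 99.7 |
| Friday's | 2.00 | 13.5 |
| Friday's | 5.00 | 33.5 |
| Friday's | 10.0 | 67.6 |
| Friday's | 15.0 | 98.8 |
| Friday's | 20.0 | 101.1 |

(standard deviation of a reading: 0.5 percentage points)

1. the winner by amount of target, in percent of the starting material charged; "neither" if no more than 2 percentage points parts them (cedar / alder / neither)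
2. how much target is there at the end, in percent of the starting material charged: cedar
3. how much target is there at the end, in percent of the starting material charged: alder

*Is one slope per run enough?* Friday's reading at 10.0 min is twice the one at 5.00 min, and the time is twice too. So the slope doesn't sag as starting material falls (zero-order), and the readings run on nearly straight to 98.8 % at 15.0 min.

*And the temperature?* An Arrhenius line through the two numbers has 44.4 kJ mol⁻¹. It puts the turnover number at 5.22 s⁻¹ for 7 °C and at 33.0 s⁻¹ for 37 °C. That is what I carry: the turnover number at the temperature of the bath.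

*Make it a time.* Divide the charge of starting material by turnover number times free enzyme, and you have a clearing time. Alder's is 19.4 min warm and 123 min cold; cedar's is 79.9 min.

*Does alder clear while warm?* No. Its 12 min is shorter than 19.4 min, so the warm stretch gives 61.7 %, and the cold one adds 22.8 %. I commit to 84.5 % for alder, and to 12.5 % for cedar.

*Where is this weakest?* Sunday's and Friday's flasks differ in free enzyme and temperature at once, so proportion to free enzyme is assumed, not read.

The forecast also names alder, with 12.5 % for cedar (9.5 % to 15 %) and 80 % for alder (60 % to 90 %), shaded down since “any enzyme lost also slows the cold stretch”.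

The flasks give 12.0 % in cedar and 82.6 % in alder, so alder holds more target than the other.

    starting material + free enzyme ⇌ first complex (K = 270 M⁻¹, k = 51000 M⁻¹ s⁻¹, Ea = 15.0 kJ mol⁻¹, ΔH = −35.0 kJ mol⁻¹)
    second complex → free enzyme + target (k = 120 s⁻¹, Ea = 61.0 kJ mol⁻¹)
    gas ⇌ second substrate, rate k3*(csat - [second substrate]) (kL = 0.180 s⁻¹)
    first complex → loaded enzyme + first product (k = 11000 s⁻¹, Ea = 45.0 kJ mol⁻¹)
    second substrate + loaded enzyme ⇌ second complex (K = 31.0 M⁻¹, k = 8.70 × 10⁵ M⁻¹ s⁻¹, Ea = 17.0 kJ mol⁻¹, ΔH = −25.0 kJ mol⁻¹)
    second substrate ⇌ dormant form (K = 9.40, k = 0.00310 s⁻¹, Ea = 86.0 kJ mol⁻¹, ΔH = 23.0 kJ mol⁻¹)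
    free enzyme → unfolded enzyme (k = 8.50 × 10⁻⁵ s⁻¹, Ea = 224 kJ mol⁻¹)
    (constants at 37 °C)

Alder beats cedar chiefly through its temperature programme: cedar on alder's programme reaches 76.5 % instead of 12.0 %, a factor of 6.38 against 6.32 from the two turnover numbers. Alder's target stands at 60.8 % at 12.0 min, where the warm clearing time gave 61.7 %. The assumed proportion meets a flask like alder with 1.00 µM of free enzyme: scaling my alder figure gives 32.5 %, and that flask holds 32.3 %.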